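## Retrosynthetic overview

1. The target is a tridepside C–B–A (A = methyl isoeverninate end, B = central isoeverninate unit, C = everninate cap). The C–B ester C–O bond is cut last, giving the didepside phenol HO–B–A and everninic acid.
2. HO–B–A comes from the deoxy-didepside H–B–A by sterically controlled C–H borylation/oxidation at C4' of ring B (C–O bond).
3. H–B–A comes from the key aryl C–O bond formation: C–H borylation of methyl 2-methoxy-6-methylbenzoate, then Cu-catalysed acyloxylation of the aryl boronate with 2-methoxy-6-methylbenzoic acid.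
4. Everninic acid comes from methyl orsellinate by selective 4-O-methylation and saponification.
5. No ring is formed: all three benzene rings are purchased, and the chain is assembled in the order A, B, C.

Assumption: the target has no stereocentre and no configurationally stable axis, so it is achiral and no stereocontrol is required.

## Route

Step 1
Reactants: 1 methyl 2-methoxy-6-methylbenzoate; 2 2-methoxy-6-methylbenzoic acid
Product: 4 methyl 2-methoxy-4-[(2-methoxy-6-methylbenzoyl)oxy]-6-methylbenzoate, via aryl pinacol boronate 3 (not isolated)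
Conditions: [Ir(OMe)(cod)]2 (1.5 mol%), dtbpy (3 mol%), B2pin2 (1.0 equiv), THF, 80 °C; evaporate volatiles; then 2 (1.5 equiv), Cu(OTf)2 (30 mol%), pyridine (3 equiv), 4 Å MS, O2 (1 atm), MeCN, 60 °C
Reagents that add atoms: bis(pinacolato)diboron, CC1(C)OB(OC1(C)C)B1OC(C)(C)C(C)(C)O1 (its Bpin group sits in intermediate 3 only)
Why: Proposed new method: a telescoped Ir-catalysed steric C–H borylation / aerobic Cu-catalysed Chan–Lam acyloxylation, in which Ir borylates only C4 of 1 (the one C–H with no ortho substituent) and boronate 3 transmetalates to a Cu(II) carboxylate of 2 that, after oxidation to Cu(III), forms the depside aryl C–O bond by reductive elimination at the carboxylate oxygen, so the doubly ortho-shielded acyl carbon of 2 is never attacked; the closest known reaction types are the one-pot C–H borylation/Chan–Lam amination or etherification of arenes and the Cu-mediated esterification of arylboronic acids with carboxylic acids, neither shown for an aryl pinacol boronate paired with a 2,6-disubstituted benzoic acid or for depside synthesis.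

Step 2
Reactants: 4 methyl 2-methoxy-4-[(2-methoxy-6-methylbenzoyl)oxy]-6-methylbenzoate
Product: 7 methyl 4-[(4-hydroxy-2-methoxy-6-methylbenzoyl)oxy]-2-methoxy-6-methylbenzoate, via aryl pinacol boronate 5 (not isolated), via aryl pinacol borate 6 (not isolated)
Conditions: [Ir(OMe)(cod)]2 (1.5 mol%), dtbpy (3 mol%), B2pin2 (1.0 equiv), THF, 80 °C; evaporate; then Oxone (1.5 equiv), acetone/H2O 1:1, rt, 15 min
Reagents that add atoms: bis(pinacolato)diboron, CC1(C)OB(OC1(C)C)B1OC(C)(C)C(C)(C)O1 (Bpin of 5 and 6); potassium peroxymonosulfate (active component of Oxone), [K+].[O-]S(=O)(=O)OO (phenolic oxygen of 7)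
Why: Known one-pot Ir-catalysed C–H borylation/Oxone oxidation (arene to phenol): both ring-A C–H bonds of 4 are flanked by two ortho substituents, so only C4' of ring B is borylated, and near-neutral Oxone converts the boronate to the phenol by 1,2-aryl migration and borate hydrolysis without cleaving either ester.

Step 3
Reactants: 8 methyl 2,4-dihydroxy-6-methylbenzoate (methyl orsellinate)
Product: 9 methyl 2-hydroxy-4-methoxy-6-methylbenzoate (methyl everninate)
Conditions: MeI (1.1 equiv), K2CO3 (1.1 equiv), acetone, 40 °C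
Reagents that add atoms: iodomethane, CI
Why: Selective Williamson O-methylation: the 4-OH is the more acidic, unchelated phenol, while the 2-OH is held in a hydrogen bond to the ester carbonyl and stays free with one equivalent of MeI.

Step 4
Reactants: 9 methyl 2-hydroxy-4-methoxy-6-methylbenzoate
Product: 11 2-hydroxy-4-methoxy-6-methylbenzoic acid (everninic acid), via potassium carboxylate 10 (not isolated)
Conditions: KOH (5 equiv), DMSO/H2O 4:1, 80 °C; then 1 M HCl, 0 °C, to pH 2
Reagents that add atoms: potassium hydroxide, [K+].[OH-]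
Why: Saponification (BAc2 ester hydrolysis) of a hindered salicylate proceeds with hot KOH in aqueous DMSO, and cold acidification avoids decarboxylation of the electron-rich acid.

Step 5
Reactants: 7 methyl 4-[(4-hydroxy-2-methoxy-6-methylbenzoyl)oxy]-2-methoxy-6-methylbenzoate; 11 2-hydroxy-4-methoxy-6-methylbenzoic acid
Product: 13 methyl 4-({4-[(2-hydroxy-4-methoxy-6-methylbenzoyl)oxy]-2-methoxy-6-methylbenzoyl}oxy)-2-methoxy-6-methylbenzoate (target), via O-acylisourea 12 (not isolated)
Conditions: 11 (1.2 equiv), DCC (1.3 equiv), toluene, rt, 48 h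
Reagents that add atoms: N,N'-dicyclohexylcarbodiimide, C(=NC1CCCCC1)=NC1CCCCC1 (its atoms sit in intermediate 12 only)
Why: Carbodiimide esterification (the classical DCC depside coupling): the unhindered 4'-phenol of 7 is the only competent nucleophile, because the 2-OH of 11 is hydrogen-bonded to its own carbonyl and its 4-position is capped as OMe, so the acid does not self-condense and needs no protecting group.

## Compound list

1 | methyl 2-methoxy-6-methylbenzoate | COC(=O)c1c(C)cccc1OC | starting material
2 | 2-methoxy-6-methylbenzoic acid | OC(=O)c1c(C)cccc1OC | starting material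
3 | methyl 2-methoxy-6-methyl-4-(4,4,5,5-tetramethyl-1,3,2-dioxaborolan-2-yl)benzoate | COC(=O)c1c(C)cc(B2OC(C)(C)C(C)(C)O2)cc1OC | intermediate
4 | methyl 2-methoxy-4-[(2-methoxy-6-methylbenzoyl)oxy]-6-methylbenzoate | COC(=O)c1c(C)cc(OC(=O)c2c(C)cccc2OC)cc1OC | intermediate
5 | methyl 2-methoxy-4-{[2-methoxy-6-methyl-4-(4,4,5,5-tetramethyl-1,3,2-dioxaborolan-2-yl)benzoyl]oxy}-6-methylbenzoate | COC(=O)c1c(C)cc(OC(=O)c2c(C)cc(B3OC(C)(C)C(C)(C)O3)cc2OC)cc1OC | intermediate
6 | methyl 2-methoxy-4-({2-methoxy-6-methyl-4-[(4,4,5,5-tetramethyl-1,3,2-dioxaborolan-2-yl)oxy]benzoyl}oxy)-6-methylbenzoate | COC(=O)c1c(C)cc(OC(=O)c2c(C)cc(OB3OC(C)(C)C(C)(C)O3)cc2OC)cc1OC | intermediate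
7 | methyl 4-[(4-hydroxy-2-methoxy-6-methylbenzoyl)oxy]-2-methoxy-6-methylbenzoate | COC(=O)c1c(C)cc(OC(=O)c2c(C)cc(O)cc2OC)cc1OC | intermediate
8 | methyl 2,4-dihydroxy-6-methylbenzoate (methyl orsellinate) | COC(=O)c1c(C)cc(O)cc1O | starting material
9 | methyl 2-hydroxy-4-methoxy-6-methylbenzoate (methyl everninate) | COC(=O)c1c(C)cc(OC)cc1O | intermediate
10 | potassium 2-hydroxy-4-methoxy-6-methylbenzoate | [K+].[O-]C(=O)c1c(C)cc(OC)cc1O | intermediate
11 | 2-hydroxy-4-methoxy-6-methylbenzoic acid (everninic acid) | OC(=O)c1c(C)cc(OC)cc1O | intermediate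
12 | N,N'-dicyclohexyl-O-(2-hydroxy-4-methoxy-6-methylbenzoyl)isourea | COc1cc(C)c(C(=O)OC(=NC2CCCCC2)NC2CCCCC2)c(O)c1 | intermediate
13 | methyl 4-({4-[(2-hydroxy-4-methoxy-6-methylbenzoyl)oxy]-2-methoxy-6-methylbenzoyl}oxy)-2-methoxy-6-methylbenzoate | COC(=O)c1c(C)cc(OC(=O)c2c(C)cc(OC(=O)c3c(C)cc(OC)cc3O)cc2OC)cc1OC | target

## Step count and risk

Total step count: 5 (steps 1 and 2 are one-pot operations). Longest linear sequence: 3 (steps 1, 2, 5, or steps 3, 4, 5).

Steps most likely to fail:

**Step 1 (proposed new step).** The aryl pinacol boronate may transmetalate slowly to copper, and the hindered carboxylate may lose out to protodeboronation, homocoupling or phenol formation. The fallback uses known chemistry, sets out from 1 and comes back at 4. Compound 1 is borylated as in step 1 to 3, which is oxidised in the same pot with Oxone in aqueous acetone. This passes through methyl 2-methoxy-6-methyl-4-[(4,4,5,5-tetramethyl-1,3,2-dioxaborolan-2-yl)oxy]benzoate F1 and gives the isolated phenol methyl 4-hydroxy-2-methoxy-6-methylbenzoate F2. F2 is then condensed with acid 2 by the classical mixed-anhydride depside esterification (TFAA, toluene, rt) to give 4.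

**Step 2.** Borylation of the larger, more coordinating didepside may be sluggish or less selective, and the phenol may over-oxidise. The fallback abandons late C–H oxidation for a protected ring-B acid; it sets out from 1 and comes back at 7. Methyl 4-hydroxy-2-methoxy-6-methylbenzoate F2, made from 1 as in the fallback to step 1, is O-benzylated (BnBr, K2CO3, DMF, 60 °C) to methyl 4-(benzyloxy)-2-methoxy-6-methylbenzoate F3. F3 is saponified (KOH, aqueous DMSO, 90 °C, then HCl) to 4-(benzyloxy)-2-methoxy-6-methylbenzoic acid F4. F4 is condensed with a second portion of F2 (TFAA, toluene, rt) to methyl 4-{[4-(benzyloxy)-2-methoxy-6-methylbenzoyl]oxy}-2-methoxy-6-methylbenzoate F5. Hydrogenolysis (H2, Pd/C, EtOAc, rt) then gives 7.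

**Step 5.** The unprotected ortho-hydroxy acid may give N-acylurea or react slowly at its hindered carbonyl. The fallback protects the 2-OH; it sets out from 9 and comes back at 13. Compound 9 is O-benzylated (BnBr, K2CO3, DMF, 80 °C) to methyl 2-(benzyloxy)-4-methoxy-6-methylbenzoate F6. F6 is saponified (KOH, aqueous DMSO, 90 °C, then HCl) to 2-(benzyloxy)-4-methoxy-6-methylbenzoic acid F7. F7 is condensed with 7 (TFAA, toluene, rt) to methyl 4-({4-[(2-(benzyloxy)-4-methoxy-6-methylbenzoyl)oxy]-2-methoxy-6-methylbenzoyl}oxy)-2-methoxy-6-methylbenzoate F8. Hydrogenolysis (H2, Pd/C, EtOAc, rt) then gives 13.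

## Further compounds

F1 | step 1 | methyl 2-methoxy-6-methyl-4-[(4,4,5,5-tetramethyl-1,3,2-dioxaborolan-2-yl)oxy]benzoate | COC(=O)c1c(C)cc(OB2OC(C)(C)C(C)(C)O2)cc1OC
F2 | step 1 | methyl 4-hydroxy-2-methoxy-6-methylbenzoate | COC(=O)c1c(C)cc(O)cc1OC
F3 | step 2 | methyl 4-(benzyloxy)-2-methoxy-6-methylbenzoate | COC(=O)c1c(C)cc(OCc2ccccc2)cc1OC
F4 | step 2 | 4-(benzyloxy)-2-methoxy-6-methylbenzoic acid | OC(=O)c1c(C)cc(OCc2ccccc2)cc1OC
F5 | step 2 | methyl 4-{[4-(benzyloxy)-2-methoxy-6-methylbenzoyl]oxy}-2-methoxy-6-methylbenzoate | COC(=O)c1c(C)cc(OC(=O)c2c(C)cc(OCc3ccccc3)cc2OC)cc1OC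
F6 | step 5 | methyl 2-(benzyloxy)-4-methoxy-6-methylbenzoate | COC(=O)c1c(C)cc(OC)cc1OCc1ccccc1
F7 | step 5 | 2-(benzyloxy)-4-methoxy-6-methylbenzoic acid | OC(=O)c1c(C)cc(OC)cc1OCc1ccccc1
F8 | step 5 | methyl 4-({4-[(2-(benzyloxy)-4-methoxy-6-methylbenzoyl)oxy]-2-methoxy-6-methylbenzoyl}oxy)-2-methoxy-6-methylbenzoate | COC(=O)c1c(C)cc(OC(=O)c2c(C)cc(OC(=O)c3c(C)cc(OC)cc3OCc3ccccc3)cc2OC)cc1OC
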